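## Retrosynthetic overview
1. Ring letters: unit 1 has rings A (benzo), C (pyranone) and B (4-methoxyphenyl). Unit 2 has rings D (benzo, bonded to ring B), F (pyranone) and E (4-hydroxyphenyl).
2. Key disconnection: both O1–C2 bonds (rings C and F) are opened at once to an open-chain (E,E)-bichalcone. In the forward direction, one catalyst-controlled double oxa-Michael closure makes both rings and both (S) centres in the last operation.
3. The two enone C=C bonds go back, by two directed aldol condensations, to a biaryl keto-aldehyde core, 2',6'-dihydroxy-4'-methoxyacetophenone (ring A) and 4-(THP-oxy)benzaldehyde (ring E).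
4. The B–D biaryl bond goes back, by Suzuki coupling, to 5-formyl-2-methoxyphenylboronic acid and the mono-iodide of the same acetophenone.
5. Ring order: A, B, D and E are bought as arenes. C and F form together at the very end.

Assumption: the 9-epi-amino cinchona thiourea pseudoenantiomer that gives the 2S series is chosen by trial (checked on the first run by the negative CD band near 290 nm typical of 2S-flavanones), and the biaryl axis is taken as freely rotating because the target string carries no axial descriptor.

## Route

Step 1
Reactants: 1 2',6'-dihydroxy-4'-methoxyacetophenone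
Product: 2 1-(2,6-dihydroxy-3-iodo-4-methoxyphenyl)ethan-1-one
Conditions: NIS (1.0 equiv), MeCN, 0 °C, 1 h, dark
Reagents that add atoms: N-iodosuccinimide (NIS), O=C1CCC(=O)N1I
Why: This is an electrophilic aromatic iodination (SEAr) of a phloroglucinol-type ring whose two free positions are symmetry-equivalent, so only one mono-iodide exists, one equivalent of NIS at 0 °C keeps the di-iodide low, and no stereocentre is formed.

Step 2
Reactants: 2 1-(2,6-dihydroxy-3-iodo-4-methoxyphenyl)ethan-1-one; 3 (5-formyl-2-methoxyphenyl)boronic acid
Product: 4 3-(3-acetyl-2,4-dihydroxy-6-methoxyphenyl)-4-methoxybenzaldehyde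
Conditions: Pd(OAc)2 (3 mol %), SPhos (6 mol %), K3PO4 (4 equiv), dioxane/H2O 5:1, 70 °C, 6 h
Reagents that add atoms: none
Why: In this Suzuki–Miyaura coupling the bulky electron-rich biarylphosphine lets zerovalent palladium insert into the hindered C–I bond and build the tri-ortho-substituted biaryl, the free phenols ride along as phenoxides, phosphate is too weak to enolise the phenoxide-deactivated acetyl group so ketone and aldehyde do not condense, and no stereocentre is formed.

Step 3
Reactants: 1 2',6'-dihydroxy-4'-methoxyacetophenone; 4 3-(3-acetyl-2,4-dihydroxy-6-methoxyphenyl)-4-methoxybenzaldehyde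
Product: 6 (E)-3-[3-(3-acetyl-2,4-dihydroxy-6-methoxyphenyl)-4-methoxyphenyl]-1-(2,6-dihydroxy-4-methoxyphenyl)prop-2-en-1-one, via racemic aldol adduct 5 (not isolated)
Conditions: 1 (1.5 equiv), LiN(SiMe3)2 (4.5 equiv), THF, −78 → −20 °C; then 4 (pre-treated with 2.0 equiv LiN(SiMe3)2, THF, −78 °C), −78 °C, 1 h; LiN(SiMe3)2 (1.5 equiv), → 23 °C, 12 h; cold 1 M HCl
Reagents that add atoms: none
Why: This is a directed crossed aldol condensation (Claisen–Schmidt type) with a preformed polylithiated hydroxyacetophenone enolate, in which addition at −78 °C to the only aldehyde outruns proton transfer to the un-enolised acetyl group of 4, the excess of 1 suppresses self-condensation of 4, and E1cB loss of hydroxide from 5 on warming gives the favoured E-enone and erases the transient carbinol centre.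

Step 4
Reactants: 6 (E)-3-[3-(3-acetyl-2,4-dihydroxy-6-methoxyphenyl)-4-methoxyphenyl]-1-(2,6-dihydroxy-4-methoxyphenyl)prop-2-en-1-one; 7 4-(tetrahydro-2H-pyran-2-yloxy)benzaldehyde (racemic acetal)
Product: 9 (E,E)-bichalcone THP ether, via racemic aldol adduct 8 (not isolated)
Conditions: 6, LiN(SiMe3)2 (5.2 equiv), THF, −78 → −20 °C; 7 (1.4 equiv), −78 °C, 1 h; LiN(SiMe3)2 (1.0 equiv), → 23 °C, 12 h; AcOH/THF quench, −20 °C
Reagents that add atoms: none
Why: The same directed aldol condensation now uses the ring-D acetyl group as the only enolisable site, the existing enone is shielded from Michael addition as an electron-rich bis-phenoxide, any part of 6 that had ring-closed is reopened by the amide base (E1cB), E1cB from 8 gives the E-enone, and the cold AcOH quench spares the THP acetal and leaves the chalcones open.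

Step 5
Reactants: 9 (E,E)-bichalcone THP ether
Product: 11 (2S,2''S)-target biflavanone, via THP-protected biflavanone 10 (not isolated)
Conditions: quinine- or quinidine-derived 9-epi-amino N-[3,5-bis(trifluoromethyl)phenyl]thiourea (20 mol %, whichever series gives (2S,2''S)-10), toluene/CH2Cl2 3:1 (0.02 M), −10 °C, 72 h; then TsOH·H2O (0.5 equiv), MeOH, 0 → 23 °C, 2 h
Reagents that add atoms: none
Why: Proposed new method: a double, enantioselective 6-endo-trig oxa-Michael closure with all ring-A and ring-D phenols free in which, at each enone, the thiourea N–H pair and the internal chelate of one ortho-OH polarise the carbonyl while the quinuclidine nitrogen deprotonates the other ortho-OH and guides it to the Si face of the β-carbon (a small-molecule copy of chalcone isomerase), so rings C and F and both (S) centres arise in one operation, ring F closes through the unhindered 6'-OH because the 2'-OH is buttressed into the chelate and shielded by the orthogonal ring B, the two independent events raise the ee of the (S,S) product statistically (Horeau effect), and the acid quench stops amine-induced retro-Michael racemisation and removes the THP group; the closest known reaction type is the cinchona-thiourea-catalysed intramolecular oxa-Michael cyclisation of ester-activated 2'-hydroxychalcones to flavanones followed by acid treatment in the same flask.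

## Compound list
1 | 1-(2,6-dihydroxy-4-methoxyphenyl)ethan-1-one (2',6'-dihydroxy-4'-methoxyacetophenone) | CC(=O)c1c(O)cc(OC)cc1O | starting material
2 | 1-(2,6-dihydroxy-3-iodo-4-methoxyphenyl)ethan-1-one | CC(=O)c1c(O)cc(OC)c(I)c1O | intermediate
3 | (5-formyl-2-methoxyphenyl)boronic acid | COc1ccc(C=O)cc1B(O)O | starting material
4 | 3-(3-acetyl-2,4-dihydroxy-6-methoxyphenyl)-4-methoxybenzaldehyde | CC(=O)c1c(O)cc(OC)c(-c2cc(C=O)ccc2OC)c1O | intermediate
5 | racemic 3-[3-(3-acetyl-2,4-dihydroxy-6-methoxyphenyl)-4-methoxyphenyl]-1-(2,6-dihydroxy-4-methoxyphenyl)-3-hydroxypropan-1-one | COc1cc(O)c(C(=O)CC(O)c2ccc(OC)c(-c3c(OC)cc(O)c(C(C)=O)c3O)c2)c(O)c1 | intermediate (not isolated)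
6 | (E)-3-[3-(3-acetyl-2,4-dihydroxy-6-methoxyphenyl)-4-methoxyphenyl]-1-(2,6-dihydroxy-4-methoxyphenyl)prop-2-en-1-one | COc1cc(O)c(C(=O)/C=C/c2ccc(OC)c(-c3c(OC)cc(O)c(C(C)=O)c3O)c2)c(O)c1 | intermediate
7 | 4-(tetrahydro-2H-pyran-2-yloxy)benzaldehyde (racemic acetal) | O=Cc1ccc(OC2CCCCO2)cc1 | starting material
8 | aldol adduct of 6 and 7: unit 1 is the E-enone, unit 2 is the β-hydroxy ketone (racemic carbinol) | COc1cc(O)c(C(=O)/C=C/c2ccc(OC)c(-c3c(OC)cc(O)c(C(=O)CC(O)c4ccc(OC5CCCCO5)cc4)c3O)c2)c(O)c1 | intermediate (not isolated)
9 | (E,E)-bichalcone THP ether: the ring-D acetyl of 6 is extended to an (E)-3-[4-(THP-oxy)phenyl]prop-2-enoyl group | COc1cc(O)c(C(=O)/C=C/c2ccc(OC)c(-c3c(OC)cc(O)c(C(=O)/C=C/c4ccc(OC5CCCCO5)cc4)c3O)c2)c(O)c1 | intermediate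
10 | (2S,2''S)-biflavanone with the ring-E hydroxyl as THP ether (THP centre unassigned) | COc1cc(O)c2c(c1)O[C@H](c1ccc(OC)c(-c3c(OC)cc4c(c3O)C(=O)C[C@@H](c3ccc(OC5CCCCO5)cc3)O4)c1)CC2=O | intermediate (not isolated)
11 | (2S,2''S)-2,3,2'',3''-tetrahydrorobustaflavone 7,4',7''-trimethyl ether (CNP0150873.1) | COc1cc(O)c2c(c1)O[C@H](c1ccc(OC)c(-c3c(OC)cc4c(c3O)C(=O)C[C@@H](c3ccc(O)cc3)O4)c1)CC2=O | target

## Step count and risks
Total steps: 5. Longest linear sequence: 5 (1 → 2 → 4 → 6 → 9 → 11).

**Step 5 is the largest risk.**
- The enones carry no activating ester, so per-site selectivity may be modest. At 90:10 per site the statistics still give about 81 % (S,S), 1 % (R,R) and 18 % mixed diastereomers. That corresponds to about 98 % ee once the diastereomers are removed by chromatography or crystallisation.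
- Ring F could also close in part through the hindered 2'-OH to the 8-linked isomer.
- The fallback sets out from 9 and comes back at 11. It replaces catalyst control by resolution with recycling.
- TsOH in MeOH removes the acetal to give the free bichalcone F5.
- NaOAc in refluxing EtOH closes both rings without stereocontrol to the biflavanone stereoisomer mixture F6.
- Preparative HPLC on a polysaccharide chiral phase delivers the (2S,2''S) isomer 11.
- All unwanted isomers, 8-linked material included, are reopened to F5 with cold aqueous KOH and rapid acidification, and then recycled.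

**Step 3 is the second risk.**
- On warming, the lithium aldolate may undergo retro-aldol cleavage. Enolate crossover could then let 4 condense with itself.
- The fallback sets out from 1 and 3 and comes back at 6. It makes the enone before the biaryl bond, so a keto-aldehyde never exists.
- A thermodynamic Claisen–Schmidt reaction of 1 with 3 (50 % aqueous KOH, EtOH, 23 °C, then cold HCl) passes through the racemic aldol adduct F1.
- This loses water to give the boronic acid chalcone F2.
- F2 is coupled with iodide 2 under the conditions of step 2 to give 6.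
- Any premature ring closure in this coupling is undone by the excess amide base of step 4.

**Step 4 is the third risk.**
- The five-fold lithiated form of 6 may be insoluble or may enolise poorly.
- The fallback sets out from 2 and 7 and comes back at 9. It joins two finished chalcones by cross-coupling instead of building the second enone on the large polyanion.
- Iodide 2 is triply lithiated with LiN(SiMe3)2 and adds to 7 to give the racemic aldol adduct F3.
- F3 eliminates to the iodochalcone THP ether F4.
- Suzuki coupling of F4 with the boronic acid chalcone F2 (Pd(OAc)2, SPhos, K3PO4, THF/H2O, 40 °C) follows.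
- A short treatment with cold 2 M KOH and a quench into cold pH 5 buffer reopens any closed ring and gives 9.

## Further compounds
F1 | step 3 | racemic [5-[3-(2,6-dihydroxy-4-methoxyphenyl)-1-hydroxy-3-oxopropyl]-2-methoxyphenyl]boronic acid | COc1cc(O)c(C(=O)CC(O)c2ccc(OC)c(B(O)O)c2)c(O)c1
F2 | step 3 | (E)-[5-[3-(2,6-dihydroxy-4-methoxyphenyl)-3-oxoprop-1-enyl]-2-methoxyphenyl]boronic acid | COc1cc(O)c(C(=O)/C=C/c2ccc(OC)c(B(O)O)c2)c(O)c1
F3 | step 4 | racemic 1-(2,6-dihydroxy-3-iodo-4-methoxyphenyl)-3-hydroxy-3-[4-(tetrahydro-2H-pyran-2-yloxy)phenyl]propan-1-one | COc1cc(O)c(C(=O)CC(O)c2ccc(OC3CCCCO3)cc2)c(O)c1I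
F4 | step 4 | (E)-1-(2,6-dihydroxy-3-iodo-4-methoxyphenyl)-3-[4-(tetrahydro-2H-pyran-2-yloxy)phenyl]prop-2-en-1-one | COc1cc(O)c(C(=O)/C=C/c2ccc(OC3CCCCO3)cc2)c(O)c1I
F5 | step 5 | free (E,E)-bichalcone (9 without the THP group) | COc1cc(O)c(C(=O)/C=C/c2ccc(OC)c(-c3c(OC)cc(O)c(C(=O)/C=C/c4ccc(O)cc4)c3O)c2)c(O)c1
F6 | step 5 | biflavanone as a mixture of all C2/C2'' stereoisomers | COc1cc(O)c2c(c1)OC(c1ccc(OC)c(-c3c(OC)cc4c(c3O)C(=O)CC(c3ccc(O)cc3)O4)c1)CC2=O
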